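(All runs stem from a simulated flask with constants of no real substance, noise included.)

Friday's run loses more starting material than it makes target: 15.7% of the charge is gone by 5.00 h, with 0% target.

in all of them: gas phase 170 mM (held)

|  | starting material | remark | time |
|---|---|---|---|
| Friday's | 1.1 M | run made earlier |  |
| flask | 0.72 M |  | 8.0 d |
Friday's run (percent of the starting material charged)

| time / h | target / % | starting material / % |
|---|---|---|
| 1.50 | 0 | 94.4 |
| 5.00 | 0 | 84.3 |
| 8.00 | 3.5 | 75.9 |
| 15.0 | 9.4 | 60.1 |
| 20.0 | 9.2 | 49.8 |

(scatter of a reading: 1 percentage point)
- at the start none of the gas phase is in solution
- how much target there is at 8.0 d, in percent of the starting material charged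
- concentration of dissolved gas in solution at 8.0 d, in percent of saturation

So you have two routes out of the starting material. Ask where the flask ends, then how fast. I count each pull as a fraction of what is left, per hour.

Target pull, read from Friday's gain between 8.00 h and 15.0 h:

g = 0.0124 h⁻¹

The gas phase is held at 170 mM in both flasks, but none of it is in solution at the start, so g belongs to Friday's window and is no constant. I carry it over as a rough average, and that is an assumption of mine.

Side pull, read from Friday's first reading:

0.0373 h⁻¹

Late in Friday's run, with g taken off, it reads lower:

0.0252 h⁻¹

So I take it as second order, proportional to the starting material present, and scale it to this flask's charge: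

s = 0.0244 h⁻¹

r = s/g = 1.97

Integrating the split over the run-down, with g held at that rough average, gives ln(one plus r) divided by r. This is the route share, an integrated selectivity: the fraction of the charge leaving by the target route.

share = 55.2%

By the target route, that rough g gives a half-life of about 2.33 d, shorter than 8.0 d, so I take the run-down as finished and commit to that share as target.

The forecast stands lower, at 11%, with 95% of saturation: “The stall suggests a cap”.

The flask gives 47.4% target and 94.9% of saturation at 8.0 d.

    gas phase ⇌ dissolved gas, rate k1*(csat - [dissolved gas]) (kL = 0.00120 min⁻¹)
    starting material + dissolved gas → target (k = 0.00290 M⁻¹ min⁻¹)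
    dissolved gas + target → over-reacted product (k = 1.30 × 10⁻⁴ M⁻¹ min⁻¹)
    2 starting material → self-condensation product (k = 2.70 × 10⁻⁴ M⁻¹ min⁻¹)

In this flask, target plus over-reacted product stands at 55.2%, so my weak link was letting target stay. Half of the target-making step's turnover is done by 1.74 d, leaving 6.26 d before the reading, shorter than target's 23 d half-life at 8.00 d, and that decay takes the share to 45.7%. Read at 3.0 d, the same flask has 15.8% starting material left; the share down to that point is 41.5%, and it holds 41.2% target plus over-reacted product.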